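Watch the substrate stall.

| flask | substrate | coupling partner | remark | time |
|---|---|---|---|---|
| zeta | 0.14 M | 0.11 M | run made earlier |  |
| beta | 0.22 M | 0.11 M | run made earlier |  |
| gamma | 0.10 M | 0.22 M | run made earlier |  |
| flask | 0.10 M | 0.110 M |  | 12 h |

| run | time / h | substrate / % | first product / % |
|---|---|---|---|
| zeta | 2.00 | 87.5 | 9.2 |
| zeta | 4.00 | 87.9 | 9.0 |
| zeta | 5.00 | 86.8 | 8.2 |
| zeta | 8.00 | 87.2 | 9.7 |
| beta | 0.500 | 91.2 | 6.9 |
| beta | 1.33 | 90.0 | 7.2 |
| beta | 3.00 | 89.2 | 7.3 |
| beta | 8.00 | 88.8 | 9.1 |
| gamma | 0.500 | 85.9 | 9.5 |
| gamma | 1.33 | 82.2 | 12.0 |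
| gamma | 3.00 | 80.7 | 12.6 |
| gamma | 8.00 | 80.2 | 11.4 |

(each reading ± 0.5 percentage points)

- the analysis behind the earlier runs scatters by 0.5 percentage points, standard deviation
- on the list of suspects stand: coupling partner + bis adduct <-> triple product; substrate + coupling partner -> first product; coupling partner -> decomposed reagent; coupling partner + first product -> bis adduct; 2 coupling partner -> homo dimer

- how much substrate there is at 12 h, in percent of the substrate charged
- how much first product there is at 12 h, in percent of the substrate charged
- how much bis adduct there is at 12 h, in percent of the substrate charged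
- how much triple product there is at 12 h, in percent of the substrate charged

I drew the substrate curve first. The beta run's first reading gave, as a chord over its first 0.500 h, a logarithmic slope of 1.67 M⁻¹ h⁻¹ per unit of partner charge, so I took 0.184 h⁻¹ as my estimate of the starting slope in the flask.

For the level, I used the zeta run, whose substrate read 87.5 % at 2.00 h and 87.2 % at 8.00 h, with a scatter of 0.5 percentage points. I defined the reach as the logarithm of substrate lost per mole per litre of coupling partner not taken up by coupling. I counted the unread part of the zeta balance as bis adduct, which put the partner use at 1.24 per substrate converted.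

reach = 0.137 ÷ 0.0877 M = 1.56 M⁻¹

Beta gave 1.47 M⁻¹, and gamma, at 0.22 M of partner, gave less, 1.15 M⁻¹. I kept the zeta value, since that run has the flask's partner charge, and went round the loop, putting each answer back in:

start, with no coupling use: 0.172
next: 0.141
next: 0.146

My level was therefore 86.4 % substrate, and the slope meets it at a knee near 0.794 h.

The forecast gave 88 % substrate, 8.8 % first product, 2.5 % bis adduct and 0.7 % triple product, reasoning that “The substrate stalls within a few hours, so the coupling partner is dying quickly.” Its substrate stood above my level.

At 12 h the flask gave 86.7 % substrate, 9.32 % first product, 3.93 % bis adduct and 0.0153 % triple product, so all four forecast values were right within the tolerance.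

    coupling partner + bis adduct ⇌ triple product (K = 14.0 M⁻¹, k = 3.20 M⁻¹ h⁻¹)
    substrate + coupling partner → first product (k = 3.30 M⁻¹ h⁻¹)
    coupling partner → decomposed reagent (k = 1.20 h⁻¹)
    coupling partner + first product → bis adduct (k = 17.0 M⁻¹ h⁻¹)
    2 coupling partner → homo dimer (k = 10.0 M⁻¹ h⁻¹)

The forecast's substrate lay 1.3 points above the flask and my level 0.30 points below it. In the flask the coupling partner, the limiting reagent, had 6.58 % of its charge left at 1.20 h. For a neighbouring flask with 0.40 M of substrate, all else as in the flask, I closed the loop for small conversion, which gave a logarithm of reach × charged [coupling partner] ÷ (1 + reach × use × charged [substrate]). That came to 0.0967, a level of 90.8 %. At 12 h that neighbouring flask stood at 90.8 % substrate.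

(Readings and results are calculated with constants of no real substance; noise was put on by code.)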